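- In Sunday's run the J peak falls faster early on than the D peak falls late: 0.438 h⁻¹ against 0.104 h⁻¹. Each k is a first-order rate constant, the fraction lost per hour. We read kD late in the run, when J is down to 1.4 %, so that little new D is still forming.

| setting | Sunday's | Saturday's | Friday's | Wednesday's | alder | ash | larch | birch |
|---|---|---|---|---|---|---|---|---|
| J | 27 mM | 14 mM | 20 mM | 27 mM | 27 mM | 27 mM | 27 mM | 27 mM (fed, over 40.0 h) |
| L | 1 equiv | 1 equiv | 1 equiv | 2 equiv | 1.00 equiv (fed, over 40.0 h) | 1.00 equiv | 1.00 equiv | 1.00 equiv |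
| remark | run made earlier | run made earlier | run made earlier | run made earlier | all but L at the start; L goes in evenly over 40.0 h, the run ends at 40 h | a closed flask charged with all of it at once and left for 40 h | a single well-mixed tank run continuously and read at steady state, 40 h in it on average | all but J at the start; J goes in evenly over 40.0 h, the run ends at 40 h |
| time |  |  |  |  | 40 h | 40 h |  | 40 h |

| run | time / h | D / % | G / % | J / % |
|---|---|---|---|---|
| Sunday's | 2.00 | 52.6 | 0.2 | 42.7 |
| Sunday's | 3.00 | 60.2 | 2.4 | 26.3 |
| Sunday's | 4.00 | 64.9 | 3.9 | 17.8 |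
| Sunday's | 6.00 | 62.6 | 5.3 | 8.4 |
| Sunday's | 10.0 | 45.7 | 9.5 | 1.4 |
| Sunday's | 15.0 | 28.7 | 16.6 | 0.4 |
| Sunday's | 25.0 | 9.6 | 19.2 | 0 |
| Saturday's | 6.00 | 64.1 | 2.5 | 7.4 |
| Saturday's | 15.0 | 29.8 | 8.9 | 0 |
| Saturday's | 20.0 | 19.8 | 11.0 | 0.4 |
| Saturday's | 30.0 | 6.8 | 13.0 | 1.0 |
| Saturday's | 40.0 | 3.7 | 13.0 | 0 |
| Saturday's | 50.0 | 1.2 | 13.9 | 0.2 |
| Friday's | 6.00 | 64.4 | 4.9 | 7.1 |
| Friday's | 15.0 | 30.0 | 11.3 | 0 |
| Friday's | 20.0 | 17.2 | 14.9 | 0 |
| Friday's | 30.0 | 5.5 | 16.9 | 0 |
| Friday's | 40.0 | 2.8 | 15.4 | 0 |
| Friday's | 50.0 | 1.1 | 15.1 | 0.5 |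
| Wednesday's | 10.0 | 40.6 | 16.7 | 1.4 |
| Wednesday's | 20.0 | 12.8 | 27.7 | 0.7 |
| Wednesday's | 30.0 | 2.4 | 29.4 | 0.7 |
| Wednesday's | 40.0 | 1.6 | 31.3 | 0 |
| Wednesday's | 50.0 | 0 | 33.1 | 1.0 |

(each reading ± 1 percentage point)

- the stated concentrations are those of everything mixed, before any reaction; amounts are the same in each set-up
- what was read earlier has a scatter of 1 percentage point, one standard deviation
- the feed brings no volume worth counting
- the earlier runs were made in a closed, stirred flask

1. the set-up with the highest amount of D at the outlet or at the end, in percent of the J put in ("none" if the first two lie within 2 percentage points) (alder / ash / larch / birch / none)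
2. amount of D at the outlet or at the end, in percent of the J put in, alder
3. amount of D at the outlet or at the end, in percent of the J put in, ash
4. amount of D at the outlet or at the end, in percent of the J put in, larch
5. amount of D at the outlet or at the end, in percent of the J put in, birch

- Saturday's run, with about half of the J, reads a D loss of 0.0985 h⁻¹, close to Sunday's. We therefore carry kD as a first-order reading for flasks with 1 equiv of L.
- Now compare two rates in birch at one moment. J is fed evenly, and kJ is far above the inverse of the feed time, so J turns into D nearly as fast as it arrives.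
- D is thus made at the feed rate and lost at kD times D. The two rates meet when D equals feed rate over kD, a quasi-steady state.
- As a share of the whole charge, that level is 24.0 %. We call it the balance share: the inverse of kD times the feed time.
- The comparison drifts towards balance. The feed lasts 4.16 lifetimes of D, and the gap shrinks to about 1.56 % of its start. Our reckoning for birch is therefore w itself.
- In ash and alder all the J goes in at the start, so their D has the whole run to age. The same factor, 1.56 %, then stands well below w.
- In larch, our tank balance gives 18.3 %, which is less than w. We pick birch.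
- The forecast also picks birch, on the ground that “feeding J keeps D young”. It gives alder 3 %, ash 2.1 %, larch 18 % and birch 22.8 %, which is 1.2 percentage points below our w.
- The flasks give alder 3.17 %, ash 2.32 %, larch 19.5 % and birch 24.8 %, so birch is highest.

    D + X → G (k = 4.80 M⁻¹ h⁻¹)
    2 X → Z (k = 1.70 M⁻¹ h⁻¹)
    X → Q (k = 0.0700 h⁻¹)
    L → X (k = 0.0480 h⁻¹)
    D → E (k = 0.0800 h⁻¹)
    J → D (k = 0.420 h⁻¹)

- Birch ends 0.80 points above w, with 6.0 % of its J still unreacted.
- The formula for w holds no concentration. Birch's neighbour with 46 mM of J ends at 23.4 %, close to w.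
- Birch has not come to rest at 40.0 h: it still holds 24.8 % of D and 5.95 % of J. Left to 400 h, birch loses that stock: G reaches 18.4 %, E reaches 81.6 % and D falls to 0 %.

The runs are simulated with made-up constants.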